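In ring B the neighbours C8 and C9 each hold one exocyclic carbon (C17 and C11), and C9 abuts the fully substituted C10. A four-carbon alkynoate leaves exactly this imprint when it adds to a C10=C5–C6=C7 diene. The synthesis therefore hinges on cutting C7–C8 and C9–C10. One intermolecular Diels–Alder reaction with methyl but-2-ynoate closes ring B, delivers C17 and C11 in place and creates C10, whose configuration is afterwards passed on to C5 and C9. The diene partner is an enantiopure ring A vinylcyclohexene. Its O3 and O18 sit in a trans-fused acetonide, which keeps the C19 methyl axial as a screen over one diene face.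

Key step: step 7

Numbering: labdane numbering is used throughout. Ring A is C1–C5 and C10; ring B is C5–C10. C17 is on C8, C11 is on C9, and C20 is on C10. On C4, C18 is the equatorial CH2O and C19 is the axial CH3. The target is an ent-labdane, (3R,4S,5S,9R,10S), with C19 and C20 on one face and H3, H5 and H9 on the other.

Assumption: the sense of induction in step 2 follows the empirical rule for chelating ketones, by which (R)-BINAP gives the (R)-carbinol when the chelating arm outranks the other alkyl arm. Should a correlation show the opposite, the (S)-ligand is used.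

Step 1
Reactants: 1 2-methylcyclohexane-1,3-dione
Product: 2 2-(hydroxymethyl)-2-methylcyclohexane-1,3-dione
Conditions: 37 % aq. HCHO (3 equiv), KHCO3 (5 mol %), H2O/THF, 0 °C → rt
Reagents that add atoms: formaldehyde, C=O
Why: Aldol-type hydroxymethylation in which the acidic 2-alkyl-1,3-dione adds through C2 to formaldehyde; dehydration is impossible at the new quaternary carbon (future C4, still prochiral), and the near-neutral medium holds back retro-aldol and ring cleavage.

Step 2
Reactants: 2 2-(hydroxymethyl)-2-methylcyclohexane-1,3-dione
Product: 3 (2S,3R)-3-hydroxy-2-(hydroxymethyl)-2-methylcyclohexan-1-one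
Conditions: H2 (50 atm), RuCl2[(R)-BINAP] (1 mol %), MeOH, 30 °C, stopped after one equivalent of H2
Reagents that add atoms: none
Why: Noyori heteroatom-directed asymmetric hydrogenation of a β-hydroxy ketone, used as a desymmetrisation: the primary hydroxyl and one carbonyl chelate divalent ruthenium so that hydride enters on the CH2OH face (O3 ends trans to C18 and cis to C19), the (R)-ligand picks the carbonyl that becomes (3R) and thereby fixes C4, and the remaining carbonyl is mismatched and reacts slowly.

Step 3
Reactants: 3 (2S,3R)-3-hydroxy-2-(hydroxymethyl)-2-methylcyclohexan-1-one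
Product: 4 trans-fused acetonide ketone (4aS,8aR)-2,2,4a-trimethylhexahydro-4H-1,3-benzodioxin-5-one
Conditions: Me2C(OMe)2, PPTS (cat.), CH2Cl2, rt
Reagents that add atoms: 2,2-dimethoxypropane, COC(C)(C)OC
Why: Acid-catalysed transketalisation of a 1,3-diol whose two oxygens are both equatorial, so the dioxane forms trans-fused and leaves C19 axial, while the lack of an α-hydrogen at C4 rules out β-elimination.

Step 4
Reactants: 4 trans-fused acetonide ketone
Product: 6 C10-methyl ketone acetonide (both C10 epimers), via lithium enolate 5 (not isolated)
Conditions: LiN(iPr)2 (1.1 equiv), THF, −78 °C; MeI, −78 → 0 °C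
Reagents that add atoms: iodomethane, CI
Why: Kinetic enolate alkylation in which only C10 can be deprotonated because C4 is quaternary, and both C10 epimers are usable because this centre becomes sp2 in step 5.

Step 5
Reactants: 6 C10-methyl ketone acetonide
Product: 8 tetrasubstituted C5=C10 enol triflate, via potassium enolate 7 (not isolated)
Conditions: KN(SiMe3)2 (1.3 equiv), THF, −78 → 0 °C; PhNTf2, 0 °C → rt
Reagents that add atoms: N-phenylbis(trifluoromethanesulfonimide), O=S(=O)(N(c1ccccc1)S(=O)(=O)C(F)(F)F)C(F)(F)F
Why: Enolate O-sulfonylation in which again a single enolate is possible, as is established for 2,2,6-trialkylcyclohexanones.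

Step 6
Reactants: 8 tetrasubstituted C5=C10 enol triflate; 9 vinylboronic acid pinacol ester
Product: 10 ring A diene (4aS,8aR)-2,2,4a,6-tetramethyl-5-vinyl-4a,7,8,8a-tetrahydro-4H-1,3-benzodioxine
Conditions: PdCl2(dppf) (5 mol %), K3PO4, 1,4-dioxane/H2O, 80 °C
Reagents that add atoms: none
Why: Suzuki–Miyaura coupling of a hindered alkenyl triflate with a vinylboronate, which attaches C6=C7 to C5 and touches no stereocentre.

Step 7
Reactants: 10 ring A diene; 11 methyl but-2-ynoate
Product: 12 bicyclic 5,8-diene ester (C5=C6 and C8=C9, CO2Me = C11 on C9, C17 methyl on C8, C20 on quaternary C10 syn to C19, 3,18-acetonide)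
Conditions: 11 (5 equiv), BHT (1 mol %), CH2Cl2, 13 kbar, 50 °C
Reagents that add atoms: none
Why: A concerted but asynchronous [4+2] cycloaddition is expected: the unsubstituted terminus C7, which carries the larger HOMO coefficient of this diene and no steric load, bonds early to the electrophilic β-carbon of 11 (future C8), while the bond from the ester-bearing α-carbon (future C9) to the fully substituted C10 lags behind and stays long in the transition state. The closest known reaction type is the Diels–Alder addition of acetylenic esters to 2,6,6-trialkyl-1-vinylcyclohexenes; pressure replaces strong heating here because 11 has one activating group only and because heat would invite a 1,5-hydrogen shift from C20 to C7. Ring B is closed as a six-membered carbocycle by suprafacial bonding at both diene termini, and the resulting 1,4-cyclohexadiene cannot aromatise since C10 is quaternary. C10 is the only new stereocentre and is governed by C4: the trans-fused dioxane holds C19 pseudoaxial and 1,3 to C10, so 11 approaches from the other face and C20 is bent onto the C19 side. Two selectivities are needed, orientation and face; the first is secured by the polarity match of C7 to the β-carbon, reinforced by the lower crowding of a late C9–C10 bond, and the second by the C19 screen in the conformationally locked ring A.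

Step 8
Reactants: 12 bicyclic 5,8-diene ester
Product: 13 trans-decalin conjugated ester (H5 anti to C19 and C20, C8=C9 retained)
Conditions: H2 (1 atm), 10 % Pd/C, EtOAc, rt
Reagents that add atoms: none
Why: Heterogeneous catalytic hydrogenation that reduces the trisubstituted C5=C6 alkene and spares the tetrasubstituted, ester-conjugated C8=C9 alkene; the two axial methyls C19 and C20 cover one face, so H5 arrives on the other and the ring fusion becomes trans.

Step 9
Reactants: 13 trans-decalin conjugated ester
Product: 15 β,γ-unsaturated ester (C8=C17 methylene; equatorial CO2Me on C9), via lithium dienolate 14 (not isolated)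
Conditions: LiN(iPr)2 (2 equiv), THF, −78 → −30 °C; inverse quench into AcOH/THF, −78 °C
Reagents that add atoms: none
Why: Deconjugative protonation of an ester dienolate, in which the lithium amide bound to the ester carbonyl reaches only the γ-hydrogens cis to it (C17, whereas C7 lies trans across C8=C9), and kinetic α-protonation of 14 occurs axially on the face away from C20, which sets H9 syn to H5 and leaves the exocyclic alkene.

Step 10
Reactants: 15 β,γ-unsaturated ester
Product: 16 C11 primary alcohol
Conditions: LiAlH4, Et2O, 0 °C
Reagents that add atoms: none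
Why: Hydride reduction of the ester, to which the acetonide and the isolated alkene are inert and which is faster than any enolisation at C9.

Step 11
Reactants: 16 C11 primary alcohol
Product: 17 C11 aldehyde
Conditions: Dess–Martin periodinane, NaHCO3, CH2Cl2, 0 °C
Reagents that add atoms: none
Why: Dess–Martin oxidation under buffered, non-basic conditions, chosen so that the β,γ-unsaturated aldehyde neither epimerises at C9 nor slips into conjugation.

Step 12
Reactants: 17 C11 aldehyde
Product: 18 C9-vinyl compound (C11=C12 beside C8=C17)
Conditions: Ph3PCH3Br, KOtBu, THF, 0 °C; then 17, −78 → 0 °C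
Reagents that add atoms: methyltriphenylphosphonium bromide, C[P+](c1ccccc1)(c1ccccc1)c1ccccc1.[Br-]
Why: Wittig methylenation with a non-stabilised ylide at low temperature, where addition to the aldehyde outruns enolisation so that C9 is preserved.

Step 13
Reactants: 18 C9-vinyl compound; 19 4-bromofuran-2(5H)-one
Product: 21 butenolide acetonide (complete C11–C16 side chain), via C12 disiamylborane 20 (not isolated)
Conditions: BH3·THF, 2-methylbut-2-ene, THF, 0 °C (gives Sia2BH); 18, 0 °C → rt; then 19, PdCl2(dppf) (5 mol %), AsPh3 (10 mol %), K3PO4, DMF/H2O, 45 °C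
Reagents that add atoms: none
Why: Hydroboration followed by B-alkyl Suzuki–Miyaura coupling, in which disiamylborane discriminates strongly for the monosubstituted C11=C12 alkene over the 1,1-disubstituted C8=C17 alkene and places boron on C12, and the primary alkyl group is the one handed to palladium and joined to C13 of the bromobutenolide.

Step 14
Reactants: 21 butenolide acetonide
Product: 22 3,18-diol
Conditions: AcOH/H2O (4:1), 35 °C
Reagents that add atoms: none
Why: Mild acid hydrolysis of the ketal, under which the exocyclic methylene of labdanes and the butenolide persist.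

Step 15
Reactants: 22 3,18-diol
Product: 23 18-O-TBS ether with free 3-OH
Conditions: TBSCl (1.1 equiv), imidazole, CH2Cl2, 0 °C
Reagents that add atoms: tert-butyldimethylsilyl chloride, C[Si](C)(Cl)C(C)(C)C
Why: Selective silylation, since the primary O18 reacts far faster than the secondary O3 that is flanked by quaternary C4.

Step 16
Reactants: 23 18-O-TBS ether with free 3-OH; 24 angelic acid
Product: 26 3-O-angelate 18-O-TBS ether, via mixed anhydride 25 (not isolated)
Conditions: 24, 2,4,6-Cl3C6H2COCl, Et3N, toluene, rt; then 23, 80 °C
Reagents that add atoms: none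
Why: Yamaguchi-type mixed-anhydride esterification run without a nucleophilic catalyst, which avoids the addition–elimination path that turns (Z)-angelates into (E)-tiglates; O3 attacks the less hindered angeloyl carbonyl of 25 and C3 keeps its configuration.

Step 17
Reactants: 26 3-O-angelate 18-O-TBS ether
Product: 27 target CNP0292066.2
Conditions: HF·pyridine, pyridine/THF, 0 °C → rt
Reagents that add atoms: none
Why: Fluoride-mediated desilylation in a weakly acidic medium that never generates a free alkoxide, so the angelate does not migrate from O3 to O18.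

Compound list
1 | 2-methylcyclohexane-1,3-dione | CC1C(=O)CCCC1=O | starting material
2 | 2-(hydroxymethyl)-2-methylcyclohexane-1,3-dione (prochiral; quaternary carbon = C4) | CC1(CO)C(=O)CCCC1=O | intermediate
3 | (2S,3R)-3-hydroxy-2-(hydroxymethyl)-2-methylcyclohexan-1-one (O3 trans to C18, cis to C19) | O=C1CCC[C@@H](O)[C@]1(C)CO | intermediate
4 | (4aS,8aR)-2,2,4a-trimethylhexahydro-4H-1,3-benzodioxin-5-one (trans-fused acetonide, C5 ketone) | O=C1CCC[C@H]2OC(C)(C)OC[C@]12C | intermediate
5 | lithium enolate of 4 (C5(OLi)=C10) | [Li]OC1=CCC[C@H]2OC(C)(C)OC[C@]12C | intermediate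
6 | C10-methyl ketone acetonide (C10 epimers) | O=C1C(C)CC[C@H]2OC(C)(C)OC[C@]12C | intermediate
7 | potassium enolate of 6 (C5(OK)=C10) | [K]OC1=C(C)CC[C@H]2OC(C)(C)OC[C@]12C | intermediate
8 | C5=C10 enol triflate | O=S(=O)(OC1=C(C)CC[C@H]2OC(C)(C)OC[C@]12C)C(F)(F)F | intermediate
9 | vinylboronic acid pinacol ester | C=CB1OC(C)(C)C(C)(C)O1 | starting material
10 | ring A diene, (4aS,8aR)-2,2,4a,6-tetramethyl-5-vinyl-4a,7,8,8a-tetrahydro-4H-1,3-benzodioxine | C=CC1=C(C)CC[C@H]2OC(C)(C)OC[C@]12C | intermediate
11 | methyl but-2-ynoate | CC#CC(=O)OC | starting material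
12 | bicyclic 5,8-diene ester (C20 syn to C19) | CC1CC=C2[C@@](C)(CC[C@H]3OC(C)(C)OC[C@]23C)C=1C(=O)OC | intermediate
13 | trans-decalin conjugated ester (H5 anti to C19/C20) | COC(=O)C1=C(C)CC[C@H]2[C@@]1(C)CC[C@H]3OC(C)(C)OC[C@]23C | intermediate
14 | lithium dienolate (C8=C17, C9=C11(OLi)OMe) | C=C1CC[C@H]2[C@@](C)(CC[C@H]3OC(C)(C)OC[C@]23C)C1=C(OC)O[Li] | intermediate
15 | β,γ-unsaturated ester (H9 syn to H5, equatorial CO2Me) | C=C1CC[C@H]2[C@@](C)(CC[C@H]3OC(C)(C)OC[C@]23C)[C@@H]1C(=O)OC | intermediate
16 | C11 primary alcohol | C=C1CC[C@H]2[C@@](C)(CC[C@H]3OC(C)(C)OC[C@]23C)[C@@H]1CO | intermediate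
17 | C11 aldehyde | C=C1CC[C@H]2[C@@](C)(CC[C@H]3OC(C)(C)OC[C@]23C)[C@@H]1C=O | intermediate
18 | C9-vinyl compound | C=C1CC[C@H]2[C@@](C)(CC[C@H]3OC(C)(C)OC[C@]23C)[C@@H]1C=C | intermediate
19 | 4-bromofuran-2(5H)-one | O=C1C=C(Br)CO1 | starting material
20 | C12 disiamylborane | C=C1CC[C@H]2[C@@](C)(CC[C@H]3OC(C)(C)OC[C@]23C)[C@@H]1CCB(C(C)C(C)C)C(C)C(C)C | intermediate
21 | butenolide acetonide | C=C1CC[C@H]2[C@@](C)(CC[C@H]3OC(C)(C)OC[C@]23C)[C@@H]1CCC1=CC(=O)OC1 | intermediate
22 | 3,18-diol | C=C1CC[C@H]2[C@@](C)(CC[C@@H](O)[C@]2(C)CO)[C@@H]1CCC1=CC(=O)OC1 | intermediate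
23 | 18-O-TBS ether, free 3-OH | C=C1CC[C@H]2[C@@](C)(CC[C@@H](O)[C@]2(C)CO[Si](C)(C)C(C)(C)C)[C@@H]1CCC1=CC(=O)OC1 | intermediate
24 | angelic acid, (Z)-2-methylbut-2-enoic acid | C/C=C(/C)C(=O)O | starting material
25 | angelic 2,4,6-trichlorobenzoic anhydride | C/C=C(/C)C(=O)OC(=O)c1c(Cl)cc(Cl)cc1Cl | intermediate
26 | 3-O-angelate 18-O-TBS ether | C=C1CC[C@H]2[C@@](C)(CC[C@@H](OC(=O)/C(C)=C\C)[C@]2(C)CO[Si](C)(C)C(C)(C)C)[C@@H]1CCC1=CC(=O)OC1 | intermediate
27 | CNP0292066.2, (3R,4S,5S,9R,10S)-3-angeloyloxy-18-hydroxy-ent-labda-8(17),13-dien-15,16-olide | C=C1CC[C@H]2[C@@](C)(CC[C@@H](OC(=O)/C(C)=C\C)[C@]2(C)CO)[C@@H]1CCC1=CC(=O)OC1 | target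

Total step count: 17. Longest linear sequence: 17 steps (1 → 27). Compounds 9, 11, 19 and 24 are bought and used as such.

Steps most likely to fail

1. Step 7. The cycloaddition may be too slow, because the diene terminus is tetrasubstituted and the alkyne is only singly activated. In that case 1,5-hydrogen migration within the diene, oligomerisation or leakage into the reversed orientation would take over. The fallback sets out from 10 and comes back at 12.
 - Methyl propiolate is brominated (NBS, AgNO3 cat., acetone, rt) to methyl 3-bromopropiolate F1, a markedly more reactive and more polarised dienophile.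
 - Its thermal cycloaddition to 10 (toluene, 90 °C) should give, under the same facial control by C19, the 8-bromo diene ester F2.
 - A Suzuki–Miyaura methylation (MeB(OH)2, PdCl2(dppf), K3PO4, 1,4-dioxane, 80 °C) then places C17 on C8 and returns to 12.

2. Step 9. Deprotonation may stray to C7, or the dienolate may equilibrate. The alkene would then end up inside ring B after protonation, or the quench would simply return conjugated material. The fallback sets out from 13 and comes back at 15, and it replaces base chemistry by a photochemical deconjugation.
 - 13 is irradiated at 254 nm (quartz, hexane, catalytic 1,2-dimethylimidazole, rt).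
 - The excited enoate undergoes a 1,5-hydrogen shift to the carbonyl oxygen. For geometric reasons this shift can start only from the γ-carbon cis to the ester, which is C17.
 - The resulting photodienol F3 ketonises under the mild base catalysis by protonation at C9 on the face away from C20, which gives 15.

3. Step 2. Chelation may be too weak on this hindered cyclic substrate. That would show as slow turnover, eroded enantioselection or over-reduction of the second carbonyl. The fallback sets out from 2 and comes back at 4, and it separates relative from absolute control.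
 - An Evans–Saksena reduction (Me4NBH(OAc)3, 1 equiv, MeCN/AcOH, −30 °C) delivers hydride from boron bound to O18. It should therefore give the same trans relationship as the racemic trans-diol F4.
 - Ketalisation as in step 3 gives the racemic acetonide ketone F5.
 - The antipodes of F5 are separated by preparative chromatography on a cellulose-based chiral phase, the (4aS,8aR) antipode being 4.

Further compounds
F1 | step 7 | methyl 3-bromopropiolate | COC(=O)C#CBr
F2 | step 7 | 8-bromo diene ester (Br on C8 in place of C17, otherwise as 12) | COC(=O)C1=C(Br)CC=C2[C@@]1(C)CC[C@H]3OC(C)(C)OC[C@]23C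
F3 | step 9 | photodienol (C8=C17, C9=C11(OH)OMe) | C=C1CC[C@H]2[C@@](C)(CC[C@H]3OC(C)(C)OC[C@]23C)C1=C(O)OC
F4 | step 2 | racemic trans-diol (3 and its mirror image) | O=C1CCC[C@@H](O)[C@]1(C)CO.O=C1CCC[C@H](O)[C@@]1(C)CO
F5 | step 2 | racemic acetonide ketone (4 and its mirror image) | O=C1CCC[C@H]2OC(C)(C)OC[C@]12C.O=C1CCC[C@@H]2OC(C)(C)OC[C@@]12C
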